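## Conventions and assumptions

- Positions follow lindenane numbering: C1–C2–C3 is the cyclopropane; C1, C3, C4, C5, C10 form the five-membered ring; C5–C10 form the six-membered ring; C14 is the methyl on C10; C11 (on C7) carries the C12 ester and the C13 methyl. C15′ is the methylene that a monomer carries on C11 and that ends as C15 on C4 of the other half.
- Compounds 3–7 are carried as mixtures of epimers at the methyl-bearing sp3 carbon, which becomes sp2 in 8.
- Assumption: the esterase of step 7 hydrolyses the pro-R ester group of 10; the fallback for step 7 does not depend on this.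
- Remark: the dienol ether is carried as a tert-butyldimethylsilyl (TBS) ether, not a trimethylsilyl ether, so that it survives the enolate triflation of step 16.

## Analysis of the target

Cycloshizukaol A (32) is a C2-symmetric head-to-tail dimer of two lindenane halves. In each half a cyclopropane (C1–C2–C3) is fused to a five-membered ring (C1, C3, C4, C5, C10), which shares the C5–C10 bond with a six-membered ring (C5–C10). The halves are joined by two C15–C11′ bonds, so that C4, C5, C6, C7, C11 and C15 of both halves form a twelve-membered ring. Each half has five stereocentres: C1 (R) and C3 (S) of the cyclopropane; the ring-fusion quaternary carbon C10 (S), whose C14 methyl lies on the same face as the C2 methylene; the C9 carbinol (R), whose hydroxyl is syn to that methyl; and the acyclic quaternary carbon C11 (R). C10 can be relayed from the cyclopropane and C9 from C10, but C11 lies outside the ring system and must be brought in enantiopure. The sensitive groups are the linear trienone C4=C5–C6=C7–C8=O with its vinylcyclopropane end (acid- and nucleophile-sensitive), the C8/C9 α-ketol (epimerisable and oxidisable under base) and the two neopentyl methyl esters. The hard points are two quaternary carbons per half, one at a ring fusion next to the cyclopropane, and closure of the macrocycle from two identical halves. The strategy rests on the six-membered ring being attached to a 4-methylbicyclo[3.1.0]hexenone through C5–C10 with C14 syn to C2: a diene supplying C6–C9 and C11 can add across C5=C10 from the face opposite the C2 methylene, which fixes C10.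

## Retrosynthetic reasoning

**32 ⇒ 31 ⇒ 28.** After removal of the two silyl groups (31), both C4–C15 bonds of the macrocycle are cut. They are the only ring bonds between an sp2 carbon and an unhindered sp3 carbon, and they are equivalent by symmetry. Cutting them gives two identical monomers 28 with an enol triflate at C4 and an iodomethyl group (C15′) on C11. Cuts at C7–C11 or C15–C11 would put the bond formation at a quaternary carbon. Forward, an alkylzinc made from the iodide must couple with the triflate of a second molecule under palladium catalysis and then close the ring. The zinc-bearing carbon has no β-hydrogen because C11 is quaternary. Within one monomer C4 and C15′ are held apart by the s-trans diene, so only dimerisation can use both ends.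

**28 ⇒ 27 ⇒ 26 ⇒ 25.** The C9–O bond is cut next. In 25 the only enolisable position is C9, so enolate hydroxylation has no regiochemical choice. The oxidant should approach anti to the axial C14 methyl and give the 9α-alcohol 26. An equilibration through the enediol to the 9β-epimer 27 is therefore planned, followed by silylation to 28 so that the hydroxyl does not quench the organozinc.

**25 ⇒ 23 ⇒ 22 ⇒ 21 ⇒ 20.** The iodide goes back through alcohol 23 to silyl ether 22. The C6=C7 double bond of 22 is removed to give silyl enol ether 21, and the C4 enol triflate is taken back to ketone 20. Triflation comes first, while C8 is still masked as its enol ether. The C4 ketone then has one enolisable position (C5; the other α-carbon is the cyclopropane bridgehead), and the choice between the C4 and C8 oxygens that a vinylogous diketone would show is avoided. The dehydrogenation must then avoid palladium because a vinyl triflate is present; the hydrogen to be removed at C6 is doubly allylic.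

**20 ⇒ 8 + 19 (key disconnection).** The six-membered ring is opened at C5–C6 and C9–C10. This gives a small, nearly flat, chiral enone 8 with one open face, and a 2-silyloxy diene 19 that already carries C11 with all its substituents. No other pair of cuts produces C10 and the C7=C8 enol ether in one step. The forward cycloaddition must pair C9 with the β-carbon C10, add anti to the C2 methylene, and overcome the low reactivity of a β,β-disubstituted enone toward a 2,3-disubstituted diene. A strong mixed aluminium Lewis acid is therefore used.

**8 ⇒ 6 ⇒ 5 ⇒ 4 ⇒ 3 ⇒ 1 + 2.** The enone comes from saturated ketone 6 by dehydrogenation, and 6 from alcohol 5. The cyclopropane and the five-membered ring are cut together by an intramolecular carbenoid cyclopropanation of terminal epoxide 4. A metal-carbene cyclopropanation of a diazoketone was not used because that substrate would carry a racemic allylic stereocentre competing with any chiral catalyst for the alkene face. In 4 the cyclopropane configuration is set by the epoxide carbon alone, which comes from 1. The methyl-bearing centre may be unselective because it is erased in 8. Epoxide 4 arises from 1 and 2 through chlorohydrin 3.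

**19 ⇒ 18 ⇒ 17 ⇒ 16 ⇒ 15 ⇒ 14 ⇒ 13 ⇒ 11 ⇒ 10 ⇒ 9.** The diene is the silyl enol ether of enone 18. The C9 methyl is disconnected (17 from enal 16), the C6 methylene is removed (16 from aldehyde 15), and 15 comes from alkene 14 by ozonolysis. C11 is then the carbon of an allylated methylmalonate. Alcohol 13 comes from reduction of the acid group of half-ester 11, 11 from the prochiral diester 10 by enzymatic differentiation of its ester groups, and 10 from 9 by allylation. The C11–C7 bond is not made directly, since attaching a vinyl carbon to a malonate carbon is difficult. The allyl group supplies C7 and C8, and C6 is added afterwards.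

## Alternatives that were turned down

**Alternative 1:** This cuts the two C7–C11 bonds of the macrocycle. Forward, two identical halves, each with a pinacolboryl group on C7 and an allylic phosphate whose γ-carbon is the future C11, would be joined by NaOMe and CuCl (monovalent copper) with a chiral N-heterocyclic carbene. An alkenylcopper at C7 attacks the γ-carbon of the partner (SN2′), and a second such event closes the ring to the divinyl macrocycle A1.
- For: C11 and the macrocycle are made in one catalytic operation, and no separate nine-step fragment is needed for C11. On step economy for C11 and on setting it by catalysis this plan is stronger than the chosen one.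
- Against: both new bonds end at all-carbon quaternary centres and use a trisubstituted alkenyl nucleophile flanked by the C8 ketal. The catalyst must override the bias of the chiral halves twice. The second event is a macrocyclisation in which α-attack and oligomerisation compete. The two vinyl groups of A1 must later be degraded to esters in the presence of the C4=C5–C6=C7 diene. The tricyclic halves still need their own ring synthesis.
- Comparison: the chosen route fixes C11 on a small molecule where its purity can be secured, and closes the macrocycle at unhindered sp2–sp3 bonds next to, not at, the quaternary carbons.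

**Alternative 2:** This cuts C1–C10 of the five-membered ring. Forward, Sc(OTf)3 (trivalent scandium) ionises a cross-conjugated dienone built from a methylcyclohexenyl and a chlorocrotonyl part. Conrotatory closure of the pentadienyl cation forms C1–C10 and gives hydrindenone A2, with the chloromethyl group (future C2) cis to C14; the cyclopropane would follow by enolate displacement of chloride.
- For: the five-membered ring and C10 come from simple acylation partners. The C9 oxygen is present from the start with its configuration, which is stronger than the chosen route, where C9 needs hydroxylation and epimerisation.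
- Against: closure onto a fully substituted terminus of an unpolarised dienone is slow, and the chloromethyl group lowers reactivity further. The sense of conrotation depends on the remote C9 silyloxy group. A2 lacks everything at C6–C8 and C11, so the C8 ketone, the C6=C7 alkene and the C7–C11 bond to a quaternary carbon would have to be installed on a finished tricycle.
- Comparison: the chosen cycloaddition delivers C6–C9 and C11 in one fragment with the correct oxidation pattern, and C10 is set by a facial bias that does not depend on a remote group.

**Alternative 3:** This cuts C3–C1 and C3–C2, so the cyclopropane and five-membered ring form together. Forward, PtCl2 (divalent platinum) activates the C3≡C4 alkyne of a propargylic acetate. A 1,2-acetate shift gives a carbene at C3, which adds to the vinyl group on C10 and gives the tricyclic enol acetate A3.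
- For: two rings form in one catalytic step. A3 is already a C4=C5 enol derivative, as good a handle for the C4–C15 bond as the enol triflate here. The C9 oxygen is in place, which is stronger than the chosen route.
- Against: the cyclohexane precursor must already hold the contiguous C9 and quaternary C10 centres with vinyl and methyl on C10. The face of carbene addition depends on the propargylic centre. A3 has C6, C7 and C8 at the alkane level, so it shares the late-stage problems of alternative 2, including the C7–C11 bond.
- Comparison: the chosen route makes the cyclopropane first, in five steps from an epoxide, uses it to control C10, and reaches the trienone by one dehydrogenation of the cycloadduct's enol ether.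

Key step: step 15

## Route

Step 1
Reactants: 1 (S)-epichlorohydrin; 2 but-2-enylmagnesium chloride
Product: 3 (2S)-1-chloro-4-methylhex-5-en-2-ol (both C4 epimers)
Conditions: THF, −30 → 0 °C; aq. NH4Cl
Reagents that add atoms: none
Why: Grignard opening of the terminal epoxide at its CH2 carbon; the allylic reagent reacts through its γ-carbon (SE2′), which gives the branched 2-methylbut-3-enyl chain. The epoxide stereocentre is untouched; the new methyl-bearing centre forms unselectively and is erased in step 5.

Step 2
Reactants: 3 (2S)-1-chloro-4-methylhex-5-en-2-ol
Product: 4 (2S)-2-(2-methylbut-3-en-1-yl)oxirane (both side-chain epimers)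
Conditions: NaOH, H2O, rt
Reagents that add atoms: none
Why: Intramolecular Williamson etherification of the chlorohydrin; the carbinol centre is not involved, so its configuration is kept.

Step 3
Reactants: 4 (2S)-2-(2-methylbut-3-en-1-yl)oxirane
Product: 5 (1S,2S,5S)-4-methylbicyclo[3.1.0]hexan-2-ol (both C4 epimers; OH trans to the cyclopropane CH2)
Conditions: lithium 2,2,6,6-tetramethylpiperidide (from the amine and n-BuLi), t-BuOMe, 0 °C → rt
Reagents that add atoms: none
Why: Intramolecular carbenoid cyclopropanation of an unsaturated terminal epoxide: the amide lithiates the epoxide CH2 trans to the chain and the alkene attacks this carbon anti to the breaking C–O bond. The carbinol keeps its configuration and both cyclopropane centres are set relative to it, in the same sense for either methyl epimer.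

Step 4
Reactants: 5 (1S,2S,5S)-4-methylbicyclo[3.1.0]hexan-2-ol
Product: 6 (1S,5S)-4-methylbicyclo[3.1.0]hexan-2-one (both C4 epimers)
Conditions: TEMPO (cat.), KBr (cat.), NaOCl, NaHCO3, CH2Cl2/H2O, 0 °C
Reagents that add atoms: none
Why: Nitroxyl-catalysed hypochlorite oxidation of a secondary alcohol; neutral, cold conditions leave the cyclopropylcarbinyl system intact.

Step 5
Reactants: 6 (1S,5S)-4-methylbicyclo[3.1.0]hexan-2-one
Product: 8 (1S,5R)-4-methylbicyclo[3.1.0]hex-3-en-2-one, via trimethylsilyl enol ether 7 (not isolated)
Conditions: LiN(i-Pr)2, Me3SiCl, THF, −78 °C; then Pd(OAc)2, MeCN, rt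
Reagents that add atoms: none
Why: Saegusa–Ito oxidation; the ketone can enolise only toward C3 because the other α-carbon is the cyclopropane bridgehead. β-Hydride elimination from the palladium enolate removes the hydrogen on the methyl-bearing carbon, so both epimers converge on one enone; the volatile product is used as a solution.

Step 6
Reactants: 9 dimethyl methylmalonate
Product: 10 dimethyl 2-methyl-2-(prop-2-en-1-yl)propanedioate
Conditions: NaH, allyl bromide, THF, 0 °C → rt
Reagents that add atoms: allyl bromide, C=CCBr
Why: Malonate alkylation; the single acidic hydrogen and a reactive allylic halide make the quaternary carbon without over-alkylation.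

Step 7
Reactants: 10 dimethyl 2-methyl-2-(prop-2-en-1-yl)propanedioate
Product: 11 (2S)-2-(methoxycarbonyl)-2-methylpent-4-enoic acid
Conditions: pig liver esterase, phosphate buffer pH 7.5, rt, pH-stat (NaOH); then HCl
Reagents that add atoms: water, O
Why: Enzymatic desymmetrisation of a prochiral 2,2-disubstituted malonate diester; hydrolysis of one enantiotopic ester group sets the configuration of the future C11 (see the assumption above).

Step 8
Reactants: 11 (2S)-2-(methoxycarbonyl)-2-methylpent-4-enoic acid
Product: 13 methyl (2S)-2-(hydroxymethyl)-2-methylpent-4-enoate, via acid chloride 12 (not isolated)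
Conditions: (COCl)2, DMF (cat.), CH2Cl2, 0 °C → rt; then NaBH4, THF/DMF, −20 → 0 °C
Reagents that add atoms: none
Why: Acid chloride formation, then borohydride reduction; the acid chloride is far more electrophilic than the neopentyl methyl ester, and borane is avoided because of the alkene. The stereocentre has no α-hydrogen and cannot epimerise.

Step 9
Reactants: 13 methyl (2S)-2-(hydroxymethyl)-2-methylpent-4-enoate
Product: 14 methyl (2S)-2-{[(tert-butyldimethylsilyl)oxy]methyl}-2-methylpent-4-enoate
Conditions: t-BuMe2SiCl, imidazole, DMF, rt
Reagents that add atoms: tert-butyldimethylsilyl chloride, CC(C)(C)[Si](C)(C)Cl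
Why: Standard silylation of a primary alcohol; the ether masks the future C15′ oxygen through the Lewis-acid step.

Step 10
Reactants: 14 methyl (2S)-2-{[(tert-butyldimethylsilyl)oxy]methyl}-2-methylpent-4-enoate
Product: 15 methyl (2S)-2-{[(tert-butyldimethylsilyl)oxy]methyl}-2-methyl-4-oxobutanoate
Conditions: O3, CH2Cl2, −78 °C; then PPh3, −78 °C → rt
Reagents that add atoms: ozone, [O-][O+]=O
Why: Ozonolysis with reductive work-up cleaves the only alkene to the aldehyde that supplies C7 (CH2) and C8 (CHO).

Step 11
Reactants: 15 methyl (2S)-2-{[(tert-butyldimethylsilyl)oxy]methyl}-2-methyl-4-oxobutanoate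
Product: 16 methyl (2S)-2-{[(tert-butyldimethylsilyl)oxy]methyl}-3-formyl-2-methylbut-3-enoate
Conditions: aq. CH2O, pyrrolidine (cat.), EtCO2H (cat.), i-PrOH, 45 °C
Reagents that add atoms: formaldehyde, C=O
Why: Amine-catalysed Mannich condensation and elimination (aldehyde α-methylenation); the aldehyde has one α-CH2, so C6 is introduced on C7 without regiochemical choice.

Step 12
Reactants: 16 methyl (2S)-2-{[(tert-butyldimethylsilyl)oxy]methyl}-3-formyl-2-methylbut-3-enoate
Product: 17 methyl (2S)-2-{[(tert-butyldimethylsilyl)oxy]methyl}-4-hydroxy-2-methyl-3-methylidenepentanoate (both C4 epimers)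
Conditions: CH3MgBr, THF, −78 °C; AcOH, −78 °C
Reagents that add atoms: methylmagnesium bromide, C[Mg]Br
Why: Grignard 1,2-addition to the enal, which reacts far faster than the hindered ester at −78 °C. The cold acidic quench keeps the γ-alkoxide from lactonising; the carbinol centre is removed in the next step.

Step 13
Reactants: 17 methyl (2S)-2-{[(tert-butyldimethylsilyl)oxy]methyl}-4-hydroxy-2-methyl-3-methylidenepentanoate
Product: 18 methyl (2S)-2-{[(tert-butyldimethylsilyl)oxy]methyl}-2-methyl-3-methylidene-4-oxopentanoate
Conditions: Dess–Martin periodinane, NaHCO3, CH2Cl2, 0 °C → rt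
Reagents that add atoms: none
Why: Dess–Martin oxidation of the allylic alcohol under buffered conditions; the bulky α-substituent protects the vinyl ketone from self-condensation.

Step 14
Reactants: 18 methyl (2S)-2-{[(tert-butyldimethylsilyl)oxy]methyl}-2-methyl-3-methylidene-4-oxopentanoate
Product: 19 methyl (2S)-4-[(tert-butyldimethylsilyl)oxy]-2-{[(tert-butyldimethylsilyl)oxy]methyl}-2-methyl-3-methylidenepent-4-enoate
Conditions: t-BuMe2SiOTf, Et3N, CH2Cl2, 0 °C
Reagents that add atoms: tert-butyldimethylsilyl triflate, CC(C)(C)[Si](C)(C)OS(=O)(=O)C(F)(F)F
Why: Soft enolisation and O-silylation of the methyl ketone, its only enolisable site, gives the 2-silyloxy-3-substituted butadiene; the ester has no α-hydrogen.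

Step 15
Reactants: 8 (1S,5R)-4-methylbicyclo[3.1.0]hex-3-en-2-one; 19 methyl (2S)-4-[(tert-butyldimethylsilyl)oxy]-2-{[(tert-butyldimethylsilyl)oxy]methyl}-2-methyl-3-methylidenepent-4-enoate
Product: 20 cis-fused tricyclic C4 ketone (1R,3S,5S,10S,11S) with C7=C8 silyl enol ether, C14 methyl and C5–H syn to the C2 methylene, and C11 bearing CH3, CO2CH3 and CH2OSi(t-Bu)Me2
Conditions: AlBr3/AlMe3 (10:1, excess), PhMe/CH2Cl2, −10 °C → rt; pyridine, aq. NaHCO3
Reagents that add atoms: none
Why: The mixed aluminium Lewis acid binds the C4 carbonyl of 8 and lowers its LUMO, and 19 adds in a concerted, asynchronous [4+2] cycloaddition in which the C9–C10 bond is more advanced than C5–C6. The closest known reaction type is the AlBr3/AlMe3-promoted Diels–Alder reaction of hindered 2-silyloxydienes with β,β-disubstituted cycloalkenones, which forms ring-fusion quaternary carbons. The six-membered ring is closed by the cycloaddition itself, both σ bonds forming suprafacially on each partner, which enforces the cis ring fusion. Regiochemistry follows from the C8 silyloxy group, which makes C9 the nucleophilic terminus and pairs it with the β-carbon C10. The new quaternary centre C10 is controlled by the cyclopropane of 8: the C2 methylene shields one face of the nearly flat bicycle, the diene adds to the other, and the C14 methyl is left syn to C2. C5 is set cis to C14 by the suprafacial addition and is erased in step 16, so endo/exo selectivity does not matter. C11 is a spectator, and its bulk at C7 favours the s-cis conformer of the diene. Excess Lewis acid is needed because the ester of 19 also binds aluminium; low temperature and a pyridine quench protect the silyl enol ether and the cyclopropyl ketone.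

Step 16
Reactants: 20 cis-fused tricyclic C4 ketone
Product: 21 C4 enol triflate (C4=C5) with the C7=C8 silyl enol ether retained
Conditions: KN(SiMe3)2, THF, −78 °C; PhNTf2, −78 → 0 °C
Reagents that add atoms: N-phenylbis(trifluoromethanesulfonimide), O=S(=O)(N(c1ccccc1)S(=O)(=O)C(F)(F)F)C(F)(F)F
Why: Enolate O-triflation; the ketone can enolise only toward C5 because C3 is a cyclopropane bridgehead and C8 is still masked, so one triflate forms. C5 becomes sp2 as in the target.

Step 17
Reactants: 21 C4 enol triflate
Product: 22 trienone triflate C4(OTf)=C5–C6=C7–C8=O with CH2OSi(t-Bu)Me2 on C11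
Conditions: DDQ, 2,4,6-collidine, PhH, rt
Reagents that add atoms: none
Why: Quinone dehydrogenation of a silyl enol ether: hydride abstraction from the doubly allylic C6 gives a silyloxy-stabilised pentadienyl cation, which loses silicon to give the C6=C7 enone. Pd(OAc)2 is avoided here because the zerovalent palladium it releases could insert into the vinyl triflate.

Step 18
Reactants: 22 trienone triflate
Product: 23 primary alcohol (C15′–OH) of the trienone triflate
Conditions: HF·pyridine, pyridine, THF, 0 °C → rt
Reagents that add atoms: none
Why: Buffered fluoride cleavage of the only remaining silyl ether; vinyl triflate, ester and enone are inert to these conditions.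

Step 19
Reactants: 23 primary alcohol
Product: 25 C15′ iodide (11R) of the trienone triflate, via alkyl triflate 24 (not isolated)
Conditions: Tf2O, 2,6-lutidine, CH2Cl2, −78 °C; then NaI, acetone, 0 °C → rt
Reagents that add atoms: sodium iodide, [Na+].[I-]
Why: Alcohol triflation and SN2 displacement by iodide; the triflate leaving group compensates for the neopentyl position. C11 has no hydrogen, so elimination is impossible, and the enol triflate is not displaced by iodide.

Step 20
Reactants: 25 C15′ iodide
Product: 26 9α-hydroxy ketone (9S; OH anti to the C14 methyl)
Conditions: NaN(SiMe3)2, THF, −78 °C; 2-(phenylsulfonyl)-3-phenyloxaziridine, −78 °C; aq. NH4Cl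
Reagents that add atoms: 2-(phenylsulfonyl)-3-phenyloxaziridine, O=S(=O)(c1ccccc1)N1OC1c1ccccc1
Why: Oxaziridine hydroxylation of a ketone enolate; C9 is the only enolisable position. The oxidant is expected to approach anti to the axial C14 methyl on the neighbouring carbon, so the α-alcohol should predominate; the neopentyl iodide is inert to the hindered base.

Step 21
Reactants: 26 9α-hydroxy ketone
Product: 27 9β-hydroxy ketone (9R; OH syn to the C14 methyl)
Conditions: DBU (0.3 equiv), PhMe, rt
Reagents that add atoms: none
Why: Base-mediated epimerisation of an α-ketol through its enediol. C9 is reprotonated from the open α face, and the 9β-alcohol is the pseudo-equatorial epimer that can hydrogen-bond in plane with the C8 carbonyl, so kinetic and thermodynamic preferences point the same way.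

Step 22
Reactants: 27 9β-hydroxy ketone
Product: 28 9β-triethylsilyl ether (iodide/enol triflate monomer)
Conditions: Et3SiOTf, 2,6-lutidine, CH2Cl2, −78 → 0 °C
Reagents that add atoms: triethylsilyl triflate, CC[Si](CC)(CC)OS(=O)(=O)C(F)(F)F
Why: Silylation of a hindered secondary alcohol with a silyl triflate; it removes the acidic hydroxyl that would protonate the organozinc and blocks α-ketol side reactions during coupling.

Step 23
Reactants: 28 9β-triethylsilyl ether monomer (two molecules)
Product: 31 9,9′-bis(triethylsilyl) ether of cycloshizukaol A, via alkylzinc iodide 29 (not isolated), via linear dimer zinc reagent 30 (not isolated)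
Conditions: Zn dust (activated with BrCH2CH2Br, Me3SiCl), LiCl, THF, 30 °C; then slow addition to Pd2(dba)3 (cat.), SPhos (cat.), THF/NMP, 50 °C, high dilution
Reagents that add atoms: none
Why: Twofold Negishi alkyl–alkenyl coupling: zinc inserts into the C–I bond to give an ester-chelated reagent with no β-hydrogen, and zerovalent palladium adds to the electron-poor C4 triflate. Within one monomer C4 and C15′ sit at the ends of an s-trans diene and cannot meet, so the first coupling is intermolecular and the second closes the twelve-membered ring. No stereocentre is touched.

Step 24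
Reactants: 31 9,9′-bis(triethylsilyl) ether
Product: 32 cycloshizukaol A
Conditions: HF·pyridine, THF, 0 °C → rt
Reagents that add atoms: none
Why: Fluoride cleavage of both triethylsilyl ethers under mildly acidic conditions; no base is present that could epimerise C9 or attack the trienone.

## Compound list

1 | (S)-epichlorohydrin, (2S)-2-(chloromethyl)oxirane | ClC[C@@H]1CO1 | starting material
2 | but-2-enylmagnesium chloride | CC=CC[Mg]Cl | starting material
3 | (2S)-1-chloro-4-methylhex-5-en-2-ol (both C4 epimers) | ClC[C@@H](O)CC(C)C=C | intermediate
4 | (2S)-2-(2-methylbut-3-en-1-yl)oxirane (both side-chain epimers) | C=CC(C)C[C@H]1CO1 | intermediate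
5 | (1S,2S,5S)-4-methylbicyclo[3.1.0]hexan-2-ol (both C4 epimers; OH trans to the cyclopropane CH2) | O[C@H]1CC(C)[C@@H]2C[C@H]12 | intermediate
6 | (1S,5S)-4-methylbicyclo[3.1.0]hexan-2-one (both C4 epimers) | O=C1CC(C)[C@@H]2C[C@H]12 | intermediate
7 | trimethyl{[(1S,5S)-4-methylbicyclo[3.1.0]hex-2-en-2-yl]oxy}silane | C[Si](C)(C)OC1=CC(C)[C@@H]2C[C@H]12 | intermediate (not isolated)
8 | (1S,5R)-4-methylbicyclo[3.1.0]hex-3-en-2-one | O=C1C=C(C)[C@@H]2C[C@H]12 | intermediate
9 | dimethyl methylmalonate | COC(=O)C(C)C(=O)OC | starting material
10 | dimethyl 2-methyl-2-(prop-2-en-1-yl)propanedioate | C=CCC(C)(C(=O)OC)C(=O)OC | intermediate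
11 | (2S)-2-(methoxycarbonyl)-2-methylpent-4-enoic acid | C=CC[C@](C)(C(=O)OC)C(=O)O | intermediate
12 | methyl (2R)-2-(chlorocarbonyl)-2-methylpent-4-enoate | C=CC[C@](C)(C(=O)OC)C(Cl)=O | intermediate (not isolated)
13 | methyl (2S)-2-(hydroxymethyl)-2-methylpent-4-enoate | C=CC[C@](C)(C(=O)OC)CO | intermediate
14 | methyl (2S)-2-{[(tert-butyldimethylsilyl)oxy]methyl}-2-methylpent-4-enoate | C=CC[C@](C)(C(=O)OC)CO[Si](C)(C)C(C)(C)C | intermediate
15 | methyl (2S)-2-{[(tert-butyldimethylsilyl)oxy]methyl}-2-methyl-4-oxobutanoate | O=CC[C@](C)(C(=O)OC)CO[Si](C)(C)C(C)(C)C | intermediate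
16 | methyl (2S)-2-{[(tert-butyldimethylsilyl)oxy]methyl}-3-formyl-2-methylbut-3-enoate | O=CC(=C)[C@](C)(C(=O)OC)CO[Si](C)(C)C(C)(C)C | intermediate
17 | methyl (2S)-2-{[(tert-butyldimethylsilyl)oxy]methyl}-4-hydroxy-2-methyl-3-methylidenepentanoate (both C4 epimers) | CC(O)C(=C)[C@](C)(C(=O)OC)CO[Si](C)(C)C(C)(C)C | intermediate
18 | methyl (2S)-2-{[(tert-butyldimethylsilyl)oxy]methyl}-2-methyl-3-methylidene-4-oxopentanoate | CC(=O)C(=C)[C@](C)(C(=O)OC)CO[Si](C)(C)C(C)(C)C | intermediate
19 | methyl (2S)-4-[(tert-butyldimethylsilyl)oxy]-2-{[(tert-butyldimethylsilyl)oxy]methyl}-2-methyl-3-methylidenepent-4-enoate | C=C(O[Si](C)(C)C(C)(C)C)C(=C)[C@](C)(C(=O)OC)CO[Si](C)(C)C(C)(C)C | intermediate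
20 | cis-fused tricyclic C4 ketone (1R,3S,5S,10S,11S): C7=C8 tert-butyldimethylsilyl enol ether, C14 methyl and C5–H syn to the C2 methylene, C11 with CH3, CO2CH3, CH2OSi(t-Bu)Me2 | O=C1[C@H]2CC([C@](C)(C(=O)OC)CO[Si](C)(C)C(C)(C)C)=C(O[Si](C)(C)C(C)(C)C)C[C@@]2(C)[C@@H]2C[C@H]12 | intermediate
21 | C4 enol triflate (C4=C5) of 20 with the C7=C8 silyl enol ether | O=S(=O)(OC1=C2CC([C@](C)(C(=O)OC)CO[Si](C)(C)C(C)(C)C)=C(O[Si](C)(C)C(C)(C)C)C[C@@]2(C)[C@@H]2C[C@H]12)C(F)(F)F | intermediate
22 | trienone triflate C4(OTf)=C5–C6=C7–C8=O with CH2OSi(t-Bu)Me2 on C11 (1R,3S,10S,11S) | O=S(=O)(OC1=C2C=C([C@](C)(C(=O)OC)CO[Si](C)(C)C(C)(C)C)C(=O)C[C@@]2(C)[C@@H]2C[C@H]12)C(F)(F)F | intermediate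
23 | trienone triflate with free C15′ hydroxyl | O=S(=O)(OC1=C2C=C([C@](C)(C(=O)OC)CO)C(=O)C[C@@]2(C)[C@@H]2C[C@H]12)C(F)(F)F | intermediate
24 | trienone triflate with C15′ alkyl triflate | O=S(=O)(OC1=C2C=C([C@](C)(C(=O)OC)COS(=O)(=O)C(F)(F)F)C(=O)C[C@@]2(C)[C@@H]2C[C@H]12)C(F)(F)F | intermediate (not isolated)
25 | trienone triflate with C15′ iodide (11R) | O=S(=O)(OC1=C2C=C([C@](C)(C(=O)OC)CI)C(=O)C[C@@]2(C)[C@@H]2C[C@H]12)C(F)(F)F | intermediate
26 | 9α-hydroxy ketone (9S; OH anti to C14) | O=S(=O)(OC1=C2C=C([C@](C)(C(=O)OC)CI)C(=O)[C@@H](O)[C@@]2(C)[C@@H]2C[C@H]12)C(F)(F)F | intermediate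
27 | 9β-hydroxy ketone (9R; OH syn to C14) | O=S(=O)(OC1=C2C=C([C@](C)(C(=O)OC)CI)C(=O)[C@H](O)[C@@]2(C)[C@@H]2C[C@H]12)C(F)(F)F | intermediate
28 | 9β-triethylsilyl ether, iodide/enol triflate monomer | O=S(=O)(OC1=C2C=C([C@](C)(C(=O)OC)CI)C(=O)[C@H](O[Si](CC)(CC)CC)[C@@]2(C)[C@@H]2C[C@H]12)C(F)(F)F | intermediate
29 | alkylzinc iodide of 28 | O=S(=O)(OC1=C2C=C([C@](C)(C(=O)OC)C[Zn]I)C(=O)[C@H](O[Si](CC)(CC)CC)[C@@]2(C)[C@@H]2C[C@H]12)C(F)(F)F | intermediate (not isolated)
30 | linear head-to-tail dimer, C15′ of one half bonded to C4 of the other, with terminal CH2ZnI and C4 triflate | O=S(=O)(OC1=C2C=C([C@](C)(C(=O)OC)CC3=C4C=C([C@](C)(C(=O)OC)C[Zn]I)C(=O)[C@H](O[Si](CC)(CC)CC)[C@@]4(C)[C@@H]4C[C@H]34)C(=O)[C@H](O[Si](CC)(CC)CC)[C@@]2(C)[C@@H]2C[C@H]12)C(F)(F)F | intermediate (not isolated)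
31 | 9,9′-bis(triethylsilyl) ether of cycloshizukaol A | COC(=O)[C@]1(C)CC2=C3C=C(C(=O)[C@H](O[Si](CC)(CC)CC)[C@@]3(C)[C@@H]3C[C@H]23)[C@](C)(C(=O)OC)CC2=C3C=C1C(=O)[C@H](O[Si](CC)(CC)CC)[C@@]3(C)[C@@H]1C[C@H]21 | intermediate
32 | cycloshizukaol A (each half 1R,3S,9R,10S,11R) | COC(=O)[C@]1(C)CC2=C3C=C(C(=O)[C@H](O)[C@@]3(C)[C@@H]3C[C@H]23)[C@](C)(C(=O)OC)CC2=C3C=C1C(=O)[C@H](O)[C@@]3(C)[C@@H]1C[C@H]21 | target

## Step count and least certain steps

Total: 24 steps. Longest linear sequence: 19 steps (steps 6–14, then 15–24, from 9). The enone branch (steps 1–5) joins at step 15.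

**Step 15 (key step).** The cycloaddition may be too slow, because a β,β-disubstituted enone meets a 2,3-disubstituted diene. The strong Lewis acid may instead open the activated cyclopropane by bromide attack, or trigger aromatising rearrangement of the bicyclic enone. The diene may also lose silicon, or the reaction may stop after the first C–C bond. The fallback sets out from 8 and 19 and returns at 20. Bromination of 8 (Br2, then Et3N) gives (1S,5R)-3-bromo-4-methylbicyclo[3.1.0]hex-3-en-2-one F1. With two acceptor groups on C5 it should react with 19 thermally or under a much milder Lewis acid (Me2AlCl, low temperature), with the same regio- and facial sense, to give the C5-bromo cycloadduct F2. Bu3SnH/AIBN then replaces bromine by hydrogen from the convex face and gives 20; C5 is erased in step 16 in any case.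

**Step 23.** Oligomerisation may outrun ring closure. The organozinc may be protonated before it couples. Zinc insertion may be sluggish at the neopentyl carbon or may reduce the electron-poor trienone. The fallback sets out from 28 and returns at 31, and separates the two couplings. Zinc reagent 29 is made from one part of 28 and added slowly to the catalyst with an excess of untouched 28, so that it meets a triflate whose partner end is still an iodide. This should give the linear iodide–triflate dimer F3, with recovery of excess 28. F3 is then converted into its zinc reagent and cyclised in a separate, highly dilute operation to 31.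

**Step 21 (with the selectivity of step 20).** The equilibrium may not favour the 9β-epimer strongly enough. Enolisation may be slow because the hydrogen to be removed in 26 is equatorial and shielded. The base may also attack the dienyl triflate or cause air oxidation of the ketol. The fallback sets out from 26 and returns at 27. Dess–Martin oxidation gives the non-enolisable C8,C9-dione F4. NaBH4/CeCl3 at −78 °C should then reduce the more electrophilic, non-conjugated C9 carbonyl from the α face, anti to the C14 methyl, which places the hydroxyl β under kinetic control.

**Step 7.** The esterase may differentiate the two ester groups of an allyl/methyl malonate only moderately, or in the opposite sense. The fallback sets out from 10 and returns at 11. Half-saponification with one equivalent of KOH gives the racemic half-ester F5. Crystallisation with 1-phenylethylamine (used as the enantiomer that gives the less soluble salt of the (S)-acid) gives the diastereomerically pure salt F6, and acidification liberates 11.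

## Further compounds

F1 | step 15 | (1S,5R)-3-bromo-4-methylbicyclo[3.1.0]hex-3-en-2-one | O=C1C(Br)=C(C)[C@@H]2C[C@H]12
F2 | step 15 | C5-bromo cycloadduct (bromine syn to the C14 methyl, otherwise as 20) | O=C1[C@@]2(Br)CC([C@](C)(C(=O)OC)CO[Si](C)(C)C(C)(C)C)=C(O[Si](C)(C)C(C)(C)C)C[C@@]2(C)[C@@H]2C[C@H]12
F3 | step 23 | linear iodide–triflate dimer (C15′ of one half bonded to C4 of the other; terminal CH2I and C4 triflate) | O=S(=O)(OC1=C2C=C([C@](C)(C(=O)OC)CC3=C4C=C([C@](C)(C(=O)OC)CI)C(=O)[C@H](O[Si](CC)(CC)CC)[C@@]4(C)[C@@H]4C[C@H]34)C(=O)[C@H](O[Si](CC)(CC)CC)[C@@]2(C)[C@@H]2C[C@H]12)C(F)(F)F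
F4 | step 21 | C8,C9-dione of the iodide/enol triflate | O=S(=O)(OC1=C2C=C([C@](C)(C(=O)OC)CI)C(=O)C(=O)[C@@]2(C)[C@@H]2C[C@H]12)C(F)(F)F
F5 | step 7 | racemic 2-(methoxycarbonyl)-2-methylpent-4-enoic acid | C=CCC(C)(C(=O)OC)C(=O)O
F6 | step 7 | 1-phenylethylammonium (2S)-2-(methoxycarbonyl)-2-methylpent-4-enoate (one diastereomer; the SMILES omits the configuration of the amine) | C=CC[C@](C)(C(=O)OC)C(=O)[O-].CC([NH3+])c1ccccc1
A1 | alternative 1 | macrocyclic dimer with C11 vinyl groups, C8 ketals and C9 silyl ethers | C1C2=C3C=C(C4(OCCO4)[C@H](O[Si](C)(C)C(C)(C)C)[C@@]3(C)[C@@H]3C[C@H]23)[C@](C)(C=C)CC2=C3C=C(C4(OCCO4)[C@H](O[Si](C)(C)C(C)(C)C)[C@@]3(C)[C@@H]3C[C@H]23)[C@]1(C)C=C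
A2 | alternative 2 | hydrindenone with C1 chloromethyl, C10 methyl and C9 silyl ether | O=C2C3=CCC[C@H](O[Si](C)(C)C(C)(C)C)[C@@]3(C)[C@H](CCl)C2
A3 | alternative 3 | tricyclic C4 enol acetate with C9 silyl ether | CC(=O)OC2=C3CCC[C@H](O[Si](C)(C)C(C)(C)C)[C@@]3(C)[C@@H]3C[C@H]23
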